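Leftover substrate opened the meeting: at 25.0 h the birch run still held 24.4% of left-handed substrate and the maple run 15.1%, each in percent of both substrates charged.

common to all: left-handed substrate 0.22 M; right-handed substrate 0.22 M; precatalyst 0.44 mM
- birch: partner 0.22 M; run made earlier
- maple: partner 0.33 M; run made earlier
- flask: partner 0.440 M; time 25 h

| run | time / h | left-handed product / % | right-handed product / % | left-handed substrate / % |
|---|---|---|---|---|
| birch | 2.00 | 2.0 | 2.8 | 48.9 |
| birch | 6.00 | 8.7 | 4.0 | 41.7 |
| birch | 12.0 | 14.3 | 9.6 | 34.0 |
| birch | 20.0 | 18.0 | 13.2 | 28.1 |
| birch | 25.0 | 18.8 | 16.4 | 24.4 |
| maple | 2.00 | 3.2 | 1.5 | 48.0 |
| maple | 4.00 | 7.0 | 4.3 | 43.3 |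
| maple | 8.00 | 15.0 | 10.3 | 30.2 |
| maple | 12.0 | 22.3 | 15.6 | 24.4 |
| maple | 25.0 | 29.1 | 25.5 | 15.1 |

(standard deviation of a reading: 1 percentage point)

- free catalyst is single-handed; left-handed substrate and right-handed substrate are mirror images of each other, charged as a racemate, each of them at the stated concentration
- the numbers in the tables scatter by 1 percentage point (one standard deviation)
- an excess is the difference of the two amounts in percent of their sum
- an excess is below zero if the other one leads

- excess of left-handed product over right-handed product in the product at 2.5 h
- excess of left-handed product over right-handed product in the product at 25 h
- part of the left-handed substrate and right-handed substrate charged together that has reacted at 25 h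

The first speaker took the right-handed substrate by difference, 40.4% in birch and 30.3% in maple, a balance that stands even if one product turns into the other. Assuming each substrate is consumed first order in itself under the same partner and free catalyst, this speaker argued that the logarithm of the share left of the left-handed charge is s times that of the right-handed charge, and pooled both runs to a selectivity factor s of 2.68.

A second speaker asked when supply stops feeding the lead of the left-handed product. The stream ratio, left-handed product made per right-handed product made, is s times left-handed over right-handed substrate. It reaches one at 61.8% reacted, and this part of both substrates reacted is the crossover conversion, beyond which the right-handed substrate feeds its product faster than the left-handed substrate feeds its own.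

The author of the forecast offered 41% at 2.5 h, then 4.5% and 64% reacted at 25 h, holding that “left product is slowly converting to right product”. The second speaker, who reckoned no conversion of their own, noted that this conversion lies 2.2 percentage points past the crossover, so late in the flask supply should be shrinking the lead too.

The flask gave 38.0%, 1.38% and 67.5%.

    partner + free catalyst + left-handed substrate → free catalyst + left-handed product (k = 29.0 M⁻² min⁻¹)
    partner + free catalyst + right-handed substrate → free catalyst + right-handed product (k = 11.0 M⁻² min⁻¹)
    left-handed product ⇌ right-handed product (k = 0.00120 min⁻¹)
    free catalyst → spent catalyst (k = 9.20 × 10⁻⁴ min⁻¹)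
    partner + precatalyst → free catalyst + spent reagent (k = 0.00660 M⁻¹ min⁻¹)

At 25.0 h the flask kept 16% of its left-handed charge and 49% of its right-handed charge, so the stream ratio read 0.846, under one, with the conversion 5.7 points past the crossover. The neighbour charged with 1.1 M of partner reacted 96.9%, which is 35 points past the crossover. Its stream ratio at 25 h read 0.0282, and its excess of left-handed over right-handed product at that time was −2.24%.

(The data are simulated with constants of no real substance.)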